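**Plan** (oxolane locants: O1, C2 aryl, C3 CH2O‑angelate, C4 benzyl, C5 CH2)
1. Retrosynthesis: cut the angelate C–O bond to give alcohol 11. Then re‑join the C3–CH2–O oxygen to the benzylic CH2 of the cis C4 arm, which uncovers a temporary second ring, the C2‑symmetric 2,6‑diaryl‑3,7‑dioxabicyclo[3.3.0]octane 10.
2. 10 is cut at O1–C2 and C3–C4 in one stroke. O1–C5–C4 is an opened terminal epoxide and C2=C3 an (E)‑cinnamyl alkene, both carried on one ether oxygen (7). 7 divides into epoxy alcohol 4 and cinnamyl bromide 6.
3. Enabling feature: the cis CH2O (C3) and CH2Ar (C4) arms are the remnant of a second oxolane. C2 is benzylic, carries a para‑methoxy donor and sits next to O1, so a radical born at C4 ends, after C3–C4 bond formation, as an easily ionised centre at C2 within reach of O1.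
4. Forward order: veratraldehyde → allylic alcohol → resolved epoxy alcohol → ether 7 → helper oxolane and then target oxolane in one pot (10) → hydrogenolysis of the helper ring → Mitsunobu angelate.
5. Stereochemistry: only the carbinol carbon of 4 comes from a catalyst (Sharpless kinetic resolution). It relays to C4, C3 and C2 in the key step and is itself erased by the hydrogenolysis. The Z‑alkene is bought with angelic acid.

Key step: step 5

Assumption: (E)‑3,4‑dimethoxycinnamyl alcohol 5 and angelic acid 12 are taken as catalogue compounds.

**Step 1**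
Reactants: 1 3,4‑dimethoxybenzaldehyde (veratraldehyde); 2 vinylmagnesium bromide
Product: 3 rac‑1‑(3,4‑dimethoxyphenyl)prop‑2‑en‑1‑ol
Conditions: 2 (1.2 equiv), THF, 0 °C; aq NH4Cl
Reagents that add atoms: none
Why: Grignard 1,2‑addition of a vinyl nucleophile to an aromatic aldehyde, in which the carbinol centre forms racemic and is sorted out in step 2.

**Step 2**
Reactants: 3 rac‑1‑(3,4‑dimethoxyphenyl)prop‑2‑en‑1‑ol
Product: 4 (R)‑(3,4‑dimethoxyphenyl)[(S)‑oxiran‑2‑yl]methanol (erythro epoxy alcohol)
Conditions: Ti(OiPr)4 (10 mol%), D‑(−)‑DIPT (12 mol%), t‑BuOOH (0.45 equiv), 4 Å MS, CH2Cl2, −20 °C; unreacted (R)‑3 removed by chromatography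
Reagents that add atoms: tert‑butyl hydroperoxide, CC(C)(C)OO
Why: Sharpless kinetic resolution (asymmetric epoxidation of a secondary allylic alcohol), in which D‑(−)‑tartrate makes (S)‑3 the fast‑reacting antipode and gives the erythro epoxy alcohol, so stopping below half conversion should fix the carbinol centre, while the epoxide centre is of no consequence because step 5 erases it.

**Step 3**
Reactants: 5 (E)‑3‑(3,4‑dimethoxyphenyl)prop‑2‑en‑1‑ol
Product: 6 (E)‑3,4‑dimethoxycinnamyl bromide
Conditions: PBr3 (0.4 equiv), Et2O, −10 → 0 °C; used crude at once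
Reagents that add atoms: phosphorus tribromide, BrP(Br)Br
Why: Bromination of a primary allylic alcohol through its phosphite ester (SN2), with retention of the E‑alkene, the product being kept cold and unpurified because the electron‑rich cinnamyl bromide ionises easily.

**Step 4**
Reactants: 4 (R)‑(3,4‑dimethoxyphenyl)[(S)‑oxiran‑2‑yl]methanol; 6 (E)‑3,4‑dimethoxycinnamyl bromide
Product: 7 (S)‑2‑[(R)‑(3,4‑dimethoxyphenyl){[(E)‑3‑(3,4‑dimethoxyphenyl)prop‑2‑en‑1‑yl]oxy}methyl]oxirane
Conditions: NaH (1.1 equiv), THF–DMF, 0 °C; then 6, 0 °C → rt
Reagents that add atoms: none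
Why: Williamson ether synthesis with a very reactive allylic bromide, which touches no stereocentre and whose aprotic, cold medium and fast capture of the alkoxide should hold back Payne‑type epoxide migration.

**Step 5**
Reactants: 7 epoxy cinnamyl ether
Product: 10 (+)‑eudesmin, via benzyltitanium alkoxide 8 (not isolated), via benzylic iodide 9 (not isolated)
Conditions: Cp2TiCl2 (2.5 equiv), Zn dust, THF, rt, the green solution added slowly to dilute 7; then I2 (1.5 equiv), THF, rt → 60 °C; aq Na2S2O3
Reagents that add atoms: none
Why: Cp2TiCl transfers one electron to the terminal epoxide and opens it at the more substituted carbon, so that C4 becomes a secondary β‑titanoxy radical (the epoxide stereocentre is erased) that adds 5‑exo‑trig to the near carbon of the cinnamyl alkene, forming C3–C4 and the helper oxolane and placing the spin on benzylic C2, where a second Cp2TiCl holds it as 8. Iodine converts 8 into the benzylic iodide 9, which ionises with the push of the para‑methoxy group and is captured by the titanium alkoxide oxygen O1 in a 5‑exo‑tet, SN1‑like closure that forms O1–C2 and the target oxolane, so that in sum the epoxide C–O bond has added across the alkene in a tethered formal (3+2) cycloaddition. The closest known reaction type is the titanocene(III)‑mediated radical cyclisation of epoxy alkenes with iodine‑induced ether closure. C4 and C3 are set together in a chair‑like Beckwith–Houk transition state in which the aryl group on the resolved carbinol carbon lies pseudo‑equatorial, so that the CH2OTi arm on C4 ends trans to that aryl group and cis to the new ArCH arm on C3. C2 is set in the closure, because the two five‑membered rings can only fuse cis and the aryl group takes the exo (convex) side, trans to the C3 arm, an outcome that reversible ionisation at this electron‑rich benzylic carbon can only reinforce. The step needs opening at the internal epoxide carbon (secured by radical stability), 5‑exo rather than 6‑endo addition (secured by the styrene‑type acceptor, which gives the benzylic radical) and cyclisation faster than reduction of the C4 radical (secured by slow addition of the titanium(III) solution at high dilution).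

**Step 6**
Reactants: 10 (+)‑eudesmin
Product: 11 [(2S,3R,4R)‑4‑(3,4‑dimethoxybenzyl)‑2‑(3,4‑dimethoxyphenyl)oxolan‑3‑yl]methanol ((+)‑lariciresinol dimethyl ether)
Conditions: H2 (1 atm), 10% Pd/C, EtOAc–AcOH, rt, stopped after uptake of 1 equiv H2; recovered 10 recycled
Reagents that add atoms: none
Why: Catalytic hydrogenolysis of a benzylic C–O bond, in which the two benzylic C–O bonds of C2‑symmetric 10 are homotopic and give the same 11, the first cleavage should be favoured statistically and by release of the bicyclo[3.3.0] strain, and only the helper benzylic stereocentre is erased while C2, C3 and C4 stay untouched.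

**Step 7**
Reactants: 11 (+)‑lariciresinol dimethyl ether; 12 angelic acid
Product: 13 leoligin
Conditions: 12 (1.5 equiv), PPh3, DIAD, THF, 0 °C → rt
Reagents that add atoms: none
Why: Mitsunobu esterification activates the primary alcohol and not the acid, so the angelate never passes through an activated acyl species that could isomerise Z to E, and the reacting carbon is a CH2 group, so no stereocentre is affected.

**Compound list**
1 | 3,4‑dimethoxybenzaldehyde (veratraldehyde) | COc1ccc(C=O)cc1OC | starting material
2 | vinylmagnesium bromide | C=C[Mg]Br | starting material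
3 | rac‑1‑(3,4‑dimethoxyphenyl)prop‑2‑en‑1‑ol | C=CC(O)c1ccc(OC)c(OC)c1 | intermediate
4 | (R)‑(3,4‑dimethoxyphenyl)[(S)‑oxiran‑2‑yl]methanol | COc1ccc(cc1OC)[C@@H](O)[C@@H]1CO1 | intermediate
5 | (E)‑3‑(3,4‑dimethoxyphenyl)prop‑2‑en‑1‑ol | COc1ccc(/C=C/CO)cc1OC | starting material
6 | (E)‑4‑(3‑bromoprop‑1‑en‑1‑yl)‑1,2‑dimethoxybenzene | COc1ccc(/C=C/CBr)cc1OC | intermediate
7 | (S)‑2‑[(R)‑(3,4‑dimethoxyphenyl){[(E)‑3‑(3,4‑dimethoxyphenyl)prop‑2‑en‑1‑yl]oxy}methyl]oxirane | COc1ccc(cc1OC)[C@@H](OC/C=C/c1ccc(OC)c(OC)c1)[C@@H]1CO1 | intermediate
8 | monocyclic (2S,3R,4R)‑oxolane with CH2O–TiCp2Cl on C3 and ArCH–TiCp2Cl on C4 (written as ions; benzylic centre undefined) | COc1ccc(cc1OC)[C@@H]1[C@@H](C[O-])[C@@H]([CH-]c2ccc(OC)c(OC)c2)CO1.[Ti+4].[Ti+4].[Cl-].[Cl-].[CH-]1C=CC=C1.[CH-]1C=CC=C1.[CH-]1C=CC=C1.[CH-]1C=CC=C1 | intermediate (not isolated)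
9 | the same oxolane with CH2O–TiCp2Cl on C3 and ArCH(I) on C4 (written as ions; iodide centre undefined) | COc1ccc(cc1OC)[C@@H]1[C@@H](C[O-])[C@@H](C(I)c2ccc(OC)c(OC)c2)CO1.[Ti+4].[Cl-].[CH-]1C=CC=C1.[CH-]1C=CC=C1 | intermediate (not isolated)
10 | (+)‑eudesmin, (1S,3aR,4S,6aR)‑1,4‑bis(3,4‑dimethoxyphenyl)tetrahydro‑1H,3H‑furo[3,4‑c]furan | COc1ccc(cc1OC)[C@@H]1[C@H]2CO[C@@H]([C@H]2CO1)c1ccc(OC)c(OC)c1 | intermediate
11 | [(2S,3R,4R)‑4‑(3,4‑dimethoxybenzyl)‑2‑(3,4‑dimethoxyphenyl)oxolan‑3‑yl]methanol | OC[C@H]1[C@@H](Cc2ccc(OC)c(OC)c2)CO[C@@H]1c1ccc(OC)c(OC)c1 | intermediate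
12 | angelic acid, (Z)‑2‑methylbut‑2‑enoic acid | C/C=C(/C)C(=O)O | starting material
13 | leoligin, [(2S,3R,4R)‑4‑(3,4‑dimethoxybenzyl)‑2‑(3,4‑dimethoxyphenyl)oxolan‑3‑yl]methyl (Z)‑2‑methylbut‑2‑enoate | C/C=C(/C)C(=O)OC[C@H]1[C@@H](Cc2ccc(OC)c(OC)c2)CO[C@@H]1c1ccc(OC)c(OC)c1 | target

**Total step count:** 7. **Longest linear sequence:** 6 (steps 1, 2, 4, 5, 6, 7).

**Steps most likely to fail**

Step 5. The benzylic centre may be reduced or may abstract hydrogen before the C–O closure. The C4 radical may be reduced and deoxygenated before it cyclises. The closure may also show incomplete exo selectivity. The fallback sets out from 7 and comes back at 11, leaving out 10 and step 6. The same titanium(III) opening and 5‑exo cyclisation are run, but the sequence is ended reductively instead of oxidatively. The carbon–titanium bond of 8 is protonated with dilute acid in place of the iodine treatment. The ArCH arm then becomes the benzyl group and the CH2O–Ti arm the hydroxymethyl group. The oxolane of 11 is in that case the ring closed by the radical step alone, and no new compound is passed.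

Step 6. The second benzylic C–O bond may be hydrogenolysed at a rate close to that of the first, so the reaction cannot be held at the mono‑cleaved stage. The fallback sets out from 10 and comes back at 11. Hydrogenolysis is driven to completion on both benzylic C–O bonds (H2, Pd/C, AcOH with a trace of strong acid). This gives the C2‑symmetric (2R,3R)‑2,3‑bis(3,4‑dimethoxybenzyl)butane‑1,4‑diol F1. One oxolane ring is then closed again by oxidative benzylic C–H etherification with one equivalent of DDQ in CH2Cl2. Hydride abstraction para to a methoxy group gives a benzylic cation. The hydroxyl group four atoms away captures it, with the aryl group trans to the neighbouring arm. Symmetry allows only one mono‑cyclised product.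

Step 4. The bromide may be lost through ionisation or hydrolysis before it is alkylated, and the epoxide may migrate within the alkoxide. The fallback sets out from 4 and comes back at 7, and it leaves out step 3 and the labile bromide. 4 is O‑allylated under neutral conditions (allyl bromide, Ag2O, CH2Cl2) to (S)‑2‑[(R)‑(allyloxy)(3,4‑dimethoxyphenyl)methyl]oxirane F2. The aryl group is then brought in by E‑selective olefin cross metathesis with commercial 3,4‑dimethoxystyrene (Hoveyda–Grubbs II catalyst, CH2Cl2, 40 °C).

**Further compounds**
F0 | step 5 | none | none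
F1 | step 6 | (2R,3R)‑2,3‑bis(3,4‑dimethoxybenzyl)butane‑1,4‑diol | OC[C@H](Cc1ccc(OC)c(OC)c1)[C@@H](Cc1ccc(OC)c(OC)c1)CO
F2 | step 4 | (S)‑2‑[(R)‑(allyloxy)(3,4‑dimethoxyphenyl)methyl]oxirane | COc1ccc(cc1OC)[C@@H](OCC=C)[C@@H]1CO1
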